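Amounts come first: in the delta run, 1 mM of solid substrate gave product at 25.6% of the charge at 20.0 s, then 21.5% at 30.0 s and 8.6% at 50.0 s.

- delta: solid substrate 1 mM; gas 0.91 mM (held); run made earlier
- flask: solid substrate 2.0 mM; gas 0.91 mM (held); time 3.0 min

delta run (percent of the solid substrate charged): time / s: product / % = 10.0: 13.8; 12.0: 17.8; 20.0: 25.6; 30.0: 21.5; 50.0: 8.6

(readings scatter by 0.5 percentage points)

- as a solid, counted per litre of solution: solid substrate
- at the start none of the gas is in solution
- at the start none of the solid substrate is in solution

1. the moment within 3.0 min at which there is most product
2. the amount of product, in percent of the solid substrate charged, at that time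

We turn the settings one at a time. Gas stands equal in both flasks, so we leave it. The window of 3.0 min is longer than the delta run's last reading, but those readings were already falling, so by hand more time adds no height. That leaves the solid, charged in this flask at twice the delta amount.

Our own reckoning freezes two things. The late fall reads as a pseudo-first-order loss with constant 0.0458 /s. We also suppose that solid enters at a steady amount per second whatever the charge, and that the delta peak marks the end of this feed. A feed of length T, losing at that constant k, keeps at its end the share one minus exp(−kT), divided by kT, of what it made. The ceiling, the share of the charge standing as product at the end of a steady feed if nothing were lost during it, then reads 39.1%. Holding the ceiling, the loss constant and the feed per second as in the delta run, we reckon for this flask a feed of 0.667 min and an estimated peak of 17.9%.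

The forecast reckons otherwise: if dissolution scales with the solid charged, then "doubling the charge leaves the percent-versus-time curve unchanged". Allowing for a possible solubility limit, it skews its time slightly later and gives 26.5% at 0.37 min.

The flask gives its most product at 0.573 min, 21.1% of the charge. With the time changed and the solid as in the delta run, the highest product stays at 25.6%; with the solid changed and the time as in the delta run, it is 21.1%. Taking 0.573 min as the feed length, the ceiling gives 19.7%, against the 21.1% found.

    starting material → intermediate A (k = 0.140 /s)
    partner + intermediate A → intermediate B (k = 350 /M/s)
    partner + intermediate B ⇌ intermediate C (K = 190 /M, k = 38.0 /M/s)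
    intermediate A ⇌ product (K = 3.00, k = 0.330 /s)
    gas ⇌ partner, rate k5*(csat - [partner]) (kL = 0.840 /s)
    solid substrate ⇌ starting material, rate k6*(cs6 - [starting material]) while solid is left; crystals form when [starting material] > cs6 (solubility = 0.630 mM, k = 0.250 /s)

For a neighbour flask with 0.80 mM of solid substrate, the feed lasts 16.0 s, and the ceiling gives 27.7%. The neighbour flask gives 26.1%.

The readings were generated by integration for an exercise.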